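**Plan**

- The target is catechin-(6′→8)-catechin: an upper (2R,3S)-flavan-3-ol (rings A, C, B) whose ring B carbon C6′ is bonded to C8 of ring D of a lower (2R,3S)-flavan-3-ol (rings D, F, E).
- The retrosynthesis first cuts both pyran O1–C2 bonds (ring C and ring F). Each C2 is benzylic to a para-oxygenated ring (B or E) that can stabilise a cation, lies next to the oxygen-bearing C3, and has the ortho phenol oxygen of ring A or ring D in reach for a six-membered closure; a carboxyl group on each C2 serves as a traceless trigger for the cation.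
- Next the two C2–C3 bonds are cut by Evans syn-aldol reactions (arylacetyl imides of rings B and E, arylacetaldehydes on rings A and D), the ring B–ring D bond by a Suzuki coupling, and both aldehyde arms go back to Claisen-derived allyl groups.
- Forward: ring B boronate plus ring D bromide give the biaryl; the upper chain is added by aldol; the ring D allyl group becomes an aldehyde; the lower chain is added by aldol; auxiliaries and phenol masks are removed; rings F and C close together by anodic double decarboxylation; desilylation and hydrogenolysis finish.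
- Stereochemistry: both C3 centres (S) come from (R)-4-benzyl-2-oxazolidinone; both C2 centres (R) are set in the ring closure by the adjacent C3 silyloxy group (2,3-trans); the aldol-derived C2 configuration is erased.

Key step: step 22

Assumption: the ring B–ring D axis carries no stereodescriptor in the target, so it is treated as configurationally undefined and intermediates from 17 onward may be mixtures of rotamers about this bond.

Abbreviations: Bn = benzyl; MOM = methoxymethyl; TBS = tert-butyldimethylsilyl; Xc = (R)-4-benzyl-2-oxo-1,3-oxazolidin-3-yl. Chain carbons carry flavan numbers: C2 bears ring B or ring E (and the carbonyl group), C3 bears oxygen, C4 is the CH2 on ring A or ring D.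

**Route**

Step 1
Reactants: 1 3,4-dihydroxyphenylacetic acid
Product: 2 benzyl [3,4-bis(benzyloxy)phenyl]acetate
Conditions: BnBr (3.5 equiv), K2CO3, DMF, 60 °C, N2
Reagents that add atoms: benzyl bromide, BrCc1ccccc1
Why: Williamson O-benzylation of both phenols and O-alkylation of the carboxylate occur together under carbonate in DMF, so one operation protects all three acidic sites.

Step 2
Reactants: 2 benzyl [3,4-bis(benzyloxy)phenyl]acetate
Product: 3 [3,4-bis(benzyloxy)phenyl]acetic acid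
Conditions: LiOH·H2O, THF/MeOH/H2O, rt; then 1 M HCl
Reagents that add atoms: lithium hydroxide, [Li+].[OH-]
Why: Saponification cleaves only the benzyl ester, aryl benzyl ethers being inert to hydroxide.

Step 3
Reactants: 3 [3,4-bis(benzyloxy)phenyl]acetic acid; 4 (R)-4-benzyl-2-oxazolidinone
Product: 6 (R)-4-benzyl-3-{[3,4-bis(benzyloxy)phenyl]acetyl}oxazolidin-2-one (ring E imide), via mixed pivalic anhydride 5 (not isolated)
Conditions: PivCl, Et3N, THF, −20 °C; then 4, LiCl, −20 °C → rt
Reagents that add atoms: none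
Why: N-acylation of the oxazolidinone through the mixed pivalic anhydride (Et3N/LiCl protocol) occurs at the unhindered arylacetyl carbonyl and does not touch the auxiliary stereocentre.

Step 4
Reactants: 2 benzyl [3,4-bis(benzyloxy)phenyl]acetate
Product: 7 benzyl [4,5-bis(benzyloxy)-2-bromophenyl]acetate
Conditions: NBS, MeCN, 0 °C → rt
Reagents that add atoms: N-bromosuccinimide, O=C1CCC(=O)N1Br
Why: Electrophilic aromatic bromination of the 3,4-dialkoxyphenylacetate takes place para to the 3-benzyloxy group and ortho to the acetic arm (C6), the least hindered activated position, which is the future C6′ of ring B.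

Step 5
Reactants: 7 benzyl [4,5-bis(benzyloxy)-2-bromophenyl]acetate
Product: 8 benzyl [4,5-bis(benzyloxy)-2-(4,4,5,5-tetramethyl-1,3,2-dioxaborolan-2-yl)phenyl]acetate (ring B boronate)
Conditions: B2pin2, Pd(dppf)Cl2 (3 mol%), KOAc, 1,4-dioxane, 90 °C
Reagents that add atoms: bis(pinacolato)diboron, CC1(C)OB(OC1(C)C)B1OC(C)(C)C(C)(C)O1
Why: Miyaura borylation (zerovalent palladium, KOAc) converts the aryl bromide into the pinacol boronate without affecting the ester or the benzyl ethers.

Step 6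
Reactants: 9 3,5-bis(benzyloxy)phenol
Product: 10 1-(allyloxy)-3,5-bis(benzyloxy)benzene
Conditions: allyl bromide, K2CO3, acetone, reflux
Reagents that add atoms: allyl bromide, C=CCBr
Why: Williamson allylation of the phenoxide.

Step 7
Reactants: 10 1-(allyloxy)-3,5-bis(benzyloxy)benzene
Product: 11 2-allyl-3,5-bis(benzyloxy)phenol
Conditions: N,N-diethylaniline, 195 °C
Reagents that add atoms: none
Why: Aromatic Claisen rearrangement, a [3,3]-sigmatropic shift followed by tautomerisation, places the allyl group on an ortho carbon, and because both ortho positions are equivalent a single phenol should result.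

Step 8
Reactants: 11 2-allyl-3,5-bis(benzyloxy)phenol
Product: 12 2-allyl-1,5-bis(benzyloxy)-3-(methoxymethoxy)benzene
Conditions: MOMCl, iPr2NEt, CH2Cl2, 0 °C → rt
Reagents that add atoms: chloromethyl methyl ether, COCCl
Why: MOM ether formation masks the phenol that would otherwise form a lactol with the aldehyde of the next step, and the acetal resists the base, boron triflate and oxidants used later.

Step 9
Reactants: 12 2-allyl-1,5-bis(benzyloxy)-3-(methoxymethoxy)benzene
Product: 14 [2,4-bis(benzyloxy)-6-(methoxymethoxy)phenyl]acetaldehyde (ring A aldehyde), via vicinal diol 13 (not isolated)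
Conditions: OsO4 (2 mol%), NaIO4, 2,6-lutidine, 1,4-dioxane/H2O (3:1), rt; used without delay
Reagents that add atoms: osmium tetroxide, O=[Os](=O)(=O)=O (oxygen carrier, regenerated by sodium periodate, [Na+].[O-]I(=O)(=O)=O)
Why: Lemieux–Johnson oxidation (catalytic dihydroxylation, then periodate glycol cleavage) shortens the allyl group to the arylacetaldehyde without over-oxidation, lutidine buffering the medium.

Step 10
Reactants: 11 2-allyl-3,5-bis(benzyloxy)phenol
Product: 15 2-allyl-3,5-bis(benzyloxy)-6-bromophenol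
Conditions: NBS (1.0 equiv), iPr2NH (10 mol%), CH2Cl2, −78 °C
Reagents that add atoms: N-bromosuccinimide, O=C1CCC(=O)N1Br
Why: Amine-mediated ortho-bromination of a phenol: the N-bromoamine formed from NBS is delivered by hydrogen bonding to the OH group to the only free ortho carbon (C6), and the phloroglucinol-type ring should react far faster than the terminal alkene at −78 °C.

Step 11
Reactants: 15 2-allyl-3,5-bis(benzyloxy)-6-bromophenol
Product: 16 2-allyl-1,5-bis(benzyloxy)-4-bromo-3-(methoxymethoxy)benzene (ring D bromide)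
Conditions: NaH, MOMCl, DMF, 0 °C
Reagents that add atoms: chloromethyl methyl ether, COCCl
Why: Williamson-type O-alkylation of the hindered sodium phenoxide with MOMCl.

Step 12
Reactants: 8 ring B boronate; 16 ring D bromide
Product: 17 benzyl {4,5-bis(benzyloxy)-2-[3-allyl-4,6-bis(benzyloxy)-2-(methoxymethoxy)phenyl]phenyl}acetate (biaryl ester)
Conditions: Pd(OAc)2 (5 mol%), SPhos (10 mol%), K3PO4, toluene/H2O (10:1), 90 °C
Reagents that add atoms: none
Why: Suzuki–Miyaura coupling in which the electron-rich biarylphosphine SPhos lets zerovalent palladium insert into the di-ortho-oxygenated C–Br bond and drives reductive elimination to the tri-ortho-substituted biaryl.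

Step 13
Reactants: 17 biaryl ester
Product: 18 {4,5-bis(benzyloxy)-2-[3-allyl-4,6-bis(benzyloxy)-2-(methoxymethoxy)phenyl]phenyl}acetic acid (biaryl acid)
Conditions: LiOH·H2O, THF/MeOH/H2O, rt; then 0.5 M HCl to pH 4, 0 °C
Reagents that add atoms: lithium hydroxide, [Li+].[OH-]
Why: Saponification of the benzyl ester, the MOM and benzyl ethers and the allyl group being stable to hydroxide and to the brief, mildly acidic work-up.

Step 14
Reactants: 18 biaryl acid; 4 (R)-4-benzyl-2-oxazolidinone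
Product: 20 (R)-4-benzyl-3-({4,5-bis(benzyloxy)-2-[3-allyl-4,6-bis(benzyloxy)-2-(methoxymethoxy)phenyl]phenyl}acetyl)oxazolidin-2-one (biaryl imide), via mixed pivalic anhydride 19 (not isolated)
Conditions: PivCl, Et3N, THF, −20 °C; then 4, LiCl, −20 °C → rt
Reagents that add atoms: none
Why: The same mixed-anhydride N-acylation as in step 3 installs the auxiliary on the ring B acetic arm.

Step 15
Reactants: 20 biaryl imide; 14 ring A aldehyde
Product: 23 (R)-4-benzyl-3-[(2R,3S)-2-{4,5-bis(benzyloxy)-2-[3-allyl-4,6-bis(benzyloxy)-2-(methoxymethoxy)phenyl]phenyl}-4-[2,4-bis(benzyloxy)-6-(methoxymethoxy)phenyl]-3-hydroxybutanoyl]oxazolidin-2-one (upper aldol adduct), via Z-boron enolate 21 (not isolated), via boron aldolate 22 (not isolated)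
Conditions: Bu2BOTf, iPr2NEt, CH2Cl2, −78 → 0 °C; then 14, −78 → 0 °C; then pH 7 buffer, MeOH, 30% H2O2, 0 °C
Reagents that add atoms: none
Why: Evans syn-aldol reaction: the Z-boron enolate adds through a chair-like Zimmerman–Traxler transition state on the face opposite the auxiliary benzyl group, which sets C3 as S (and the later erased C2 as R).

Step 16
Reactants: 23 upper aldol adduct
Product: 24 3-O-TBS ether of 23: Xc–CO–C2H(ring B)–C3H(OTBS)–C4H2–ring A(OMOM), chain (2R,3S), ring B bonded to the allyl-bearing ring D(OMOM)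
Conditions: TBSOTf, 2,6-lutidine, CH2Cl2, −78 → 0 °C
Reagents that add atoms: tert-butyldimethylsilyl triflate, CC(C)(C)[Si](C)(C)OS(=O)(=O)C(F)(F)F
Why: Silylation of the secondary alcohol with the silyl triflate blocks retro-aldol pathways and provides the bulky C3 substituent needed in step 22.

Step 17
Reactants: 24 silylated upper adduct
Product: 26 biaryl aldehyde: 24 in which the ring D allyl group has become a 2-oxoethyl group, via vicinal diol 25 (not isolated)
Conditions: OsO4 (5 mol%), NaIO4, 2,6-lutidine, 1,4-dioxane/H2O (3:1), rt; used without delay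
Reagents that add atoms: osmium tetroxide, O=[Os](=O)(=O)=O (oxygen carrier, regenerated by sodium periodate, [Na+].[O-]I(=O)(=O)=O)
Why: Lemieux–Johnson oxidation of the only alkene unveils the ring D acetaldehyde while the imide, silyl ether and acetal groups are untouched.

Step 18
Reactants: 6 ring E imide; 26 biaryl aldehyde
Product: 29 bis-imide mono-alcohol: 26 in which the ring D arm has become C4H2–C3H(OH)–C2H(ring E)–CO–Xc with the (2R,3S) configuration, via Z-boron enolate 27 (not isolated), via boron aldolate 28 (not isolated)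
Conditions: 6 (1.5 equiv), Bu2BOTf, iPr2NEt, CH2Cl2, −78 → 0 °C; then 26, −78 → 0 °C; then pH 7 buffer, MeOH, 30% H2O2, 0 °C
Reagents that add atoms: none
Why: Second Evans syn-aldol reaction, in which the preformed Z-boron enolate of the ring E imide adds to the ring D aldehyde under auxiliary control (Zimmerman–Traxler chair) and sets the lower C3 as S.

Step 19
Reactants: 29 bis-imide mono-alcohol
Product: 30 bis-imide bis-TBS ether (both chains Xc–CO–C2H(aryl)–C3H(OTBS)–C4H2–aryl, each 2R,3S)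
Conditions: TBSOTf, 2,6-lutidine, CH2Cl2, −78 → 0 °C
Reagents that add atoms: tert-butyldimethylsilyl triflate, CC(C)(C)[Si](C)(C)OS(=O)(=O)C(F)(F)F
Why: Silylation of the remaining secondary alcohol, as in step 16.

Step 20
Reactants: 30 bis-imide bis-TBS ether
Product: 32 bis(carboxylic acid) with both phenols as MOM ethers (both chains HO2C–C2H(aryl)–C3H(OTBS)–C4H2–aryl and each 2R,3S), via bis(peroxy acid) 31 (not isolated)
Conditions: LiOH·H2O, 30% H2O2, THF/H2O (3:1), 0 °C → rt; then Na2SO3; then 0.5 M HCl to pH 4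
Reagents that add atoms: hydrogen peroxide (as lithium hydroperoxide), OO
Why: Hydroperoxide attacks the exocyclic imide carbonyl selectively (LiOOH hydrolysis), sulfite reduces the peracids and the silyl ethers prevent retro-aldol, while any epimerisation at C2 is harmless because that centre is erased.

Step 21
Reactants: 32 bis-acid bis-MOM ether
Product: 33 bis(2-aryl-3-silyloxy carboxylic acid) with free ring A and ring D phenols (seco acid; both chains 2R,3S)
Conditions: ZnBr2, n-PrSH, CH2Cl2, 0 °C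
Reagents that add atoms: none
Why: Lewis acid–thiol cleavage of the aryl MOM ethers: ZnBr2 activates the acetal and the thiol traps the methoxymethyl cation, which protects the nucleophilic rings from alkylation and should leave the hindered secondary silyl ethers and the benzyl ethers in place.

Step 22
Reactants: 33 seco acid
Product: 35 octa-O-benzyl-3,3″-bis-O-TBS-catechin-(6′→8)-catechin: upper (2R,3S)-5,7,3′,4′-tetrabenzyloxy-3-silyloxyflavan bonded from C6′ to C8 of the lower (2R,3S)-5,7,3′,4′-tetrabenzyloxy-3-silyloxyflavan, via ring F-closed monoacid 34 (not isolated)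
Conditions: graphite anode, Pt cathode, undivided cell, constant current (ca. 5 mA cm−2, 4.5–5 F mol−1), 2,4,6-collidine (2.2 equiv), n-Bu4NPF6 (0.1 M), 3 Å MS, CH2Cl2, rt
Reagents that add atoms: none
Why: Proposed new method: each carboxylate (formed with collidine, the phenols staying neutral) is oxidised at the graphite anode and loses CO2, and the benzylic radical is oxidised again to a cation stabilised by the para benzyloxy group of ring E or ring B; the closest known reaction type is the Hofer–Moest (non-Kolbe) decarboxylative etherification of arylacetic acids with added alcohols, here made intramolecular with a phenol and run at two sites of one molecule. Ring F closes by 6-exo-trig attack of the ring D phenol oxygen on the lower cation (assumed to form first because it is less hindered, hence intermediate 34), and ring C closes in the same 6-exo-trig mode by attack of the ring A phenol oxygen on the upper cation. Each new C2 centre (R) is controlled by the adjacent C3 centre: in the chair-like transition state the OTBS group is pseudo-equatorial and the aryl group of the planar cation takes the other pseudo-equatorial site, giving the 2,3-trans isomer, which is also the more stable one should the benzylic ether re-ionise. The step needs cation formation at C2 only and oxidation of carboxylate in preference to the free phenols; the first is secured by the carboxyl group itself (no C–H oxidation at the more electron-rich C4), the second should follow from the carboxylates being the only anions at the anode and from stopping the charge a little above 2 F per carboxyl group. The C2 configuration inherited from the aldol steps is erased, so only C3 has to be carried through.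

Step 23
Reactants: 35 octabenzyl bis-silyl biflavan
Product: 36 octa-O-benzyl-catechin-(6′→8)-catechin (both C3 hydroxyls free; 2R,3S in both units)
Conditions: TBAF, THF, 0 °C → rt; then aq. NH4Cl
Reagents that add atoms: none
Why: Fluoride-induced cleavage of both secondary silyl ethers, the benzyl ethers and the flavan rings being inert.

Step 24
Reactants: 36 octabenzyl biflavan diol
Product: 37 catechin-(6′→8)-catechin, (2R,3S)-2-{2-[(2R,3S)-2-(3,4-dihydroxyphenyl)-3,5,7-trihydroxychroman-8-yl]-4,5-dihydroxyphenyl}chroman-3,5,7-triol (target)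
Conditions: H2 (1 atm), Pd(OH)2/C, THF/MeOH, rt
Reagents that add atoms: none
Why: Hydrogenolysis of the eight aryl benzyl ethers over Pd(OH)2 on carbon under neutral conditions, which are expected to spare the benzylic C2–O1 bonds of the flavans, releases the target.

**Compound list**

1 | 3,4-dihydroxyphenylacetic acid | OC(=O)Cc1ccc(O)c(O)c1 | starting material
2 | benzyl [3,4-bis(benzyloxy)phenyl]acetate | O=C(OCc1ccccc1)Cc1ccc(OCc2ccccc2)c(OCc2ccccc2)c1 | intermediate
3 | [3,4-bis(benzyloxy)phenyl]acetic acid | OC(=O)Cc1ccc(OCc2ccccc2)c(OCc2ccccc2)c1 | intermediate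
4 | (R)-4-benzyl-2-oxazolidinone | O=C1N[C@H](Cc2ccccc2)CO1 | starting material
5 | mixed pivalic anhydride of 3 (not isolated) | CC(C)(C)C(=O)OC(=O)Cc1ccc(OCc2ccccc2)c(OCc2ccccc2)c1 | intermediate
6 | (R)-4-benzyl-3-{[3,4-bis(benzyloxy)phenyl]acetyl}oxazolidin-2-one (ring E imide) | O=C(Cc1ccc(OCc2ccccc2)c(OCc2ccccc2)c1)N1C(=O)OC[C@H]1Cc1ccccc1 | intermediate
7 | benzyl [4,5-bis(benzyloxy)-2-bromophenyl]acetate | O=C(OCc1ccccc1)Cc1cc(OCc2ccccc2)c(OCc2ccccc2)cc1Br | intermediate
8 | benzyl [4,5-bis(benzyloxy)-2-(4,4,5,5-tetramethyl-1,3,2-dioxaborolan-2-yl)phenyl]acetate (ring B boronate) | O=C(OCc1ccccc1)Cc1cc(OCc2ccccc2)c(OCc2ccccc2)cc1B1OC(C)(C)C(C)(C)O1 | intermediate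
9 | 3,5-bis(benzyloxy)phenol | Oc1cc(OCc2ccccc2)cc(OCc2ccccc2)c1 | starting material
10 | 1-(allyloxy)-3,5-bis(benzyloxy)benzene | C=CCOc1cc(OCc2ccccc2)cc(OCc2ccccc2)c1 | intermediate
11 | 2-allyl-3,5-bis(benzyloxy)phenol | C=CCc1c(O)cc(OCc2ccccc2)cc1OCc1ccccc1 | intermediate
12 | 2-allyl-1,5-bis(benzyloxy)-3-(methoxymethoxy)benzene | C=CCc1c(OCOC)cc(OCc2ccccc2)cc1OCc1ccccc1 | intermediate
13 | 3-[2,4-bis(benzyloxy)-6-(methoxymethoxy)phenyl]propane-1,2-diol, racemic (not isolated) | OCC(O)Cc1c(OCOC)cc(OCc2ccccc2)cc1OCc1ccccc1 | intermediate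
14 | [2,4-bis(benzyloxy)-6-(methoxymethoxy)phenyl]acetaldehyde (ring A aldehyde) | O=CCc1c(OCOC)cc(OCc2ccccc2)cc1OCc1ccccc1 | intermediate
15 | 2-allyl-3,5-bis(benzyloxy)-6-bromophenol | C=CCc1c(O)c(Br)c(OCc2ccccc2)cc1OCc1ccccc1 | intermediate
16 | 2-allyl-1,5-bis(benzyloxy)-4-bromo-3-(methoxymethoxy)benzene (ring D bromide) | C=CCc1c(OCOC)c(Br)c(OCc2ccccc2)cc1OCc1ccccc1 | intermediate
17 | benzyl {4,5-bis(benzyloxy)-2-[3-allyl-4,6-bis(benzyloxy)-2-(methoxymethoxy)phenyl]phenyl}acetate (biaryl ester) | O=C(OCc1ccccc1)Cc1cc(OCc2ccccc2)c(OCc2ccccc2)cc1-c1c(OCOC)c(CC=C)c(OCc2ccccc2)cc1OCc1ccccc1 | intermediate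
18 | {4,5-bis(benzyloxy)-2-[3-allyl-4,6-bis(benzyloxy)-2-(methoxymethoxy)phenyl]phenyl}acetic acid (biaryl acid) | OC(=O)Cc1cc(OCc2ccccc2)c(OCc2ccccc2)cc1-c1c(OCOC)c(CC=C)c(OCc2ccccc2)cc1OCc1ccccc1 | intermediate
19 | mixed pivalic anhydride of 18 (not isolated) | CC(C)(C)C(=O)OC(=O)Cc1cc(OCc2ccccc2)c(OCc2ccccc2)cc1-c1c(OCOC)c(CC=C)c(OCc2ccccc2)cc1OCc1ccccc1 | intermediate
20 | (R)-4-benzyl-3-({4,5-bis(benzyloxy)-2-[3-allyl-4,6-bis(benzyloxy)-2-(methoxymethoxy)phenyl]phenyl}acetyl)oxazolidin-2-one (biaryl imide) | O=C(Cc1cc(OCc2ccccc2)c(OCc2ccccc2)cc1-c1c(OCOC)c(CC=C)c(OCc2ccccc2)cc1OCc1ccccc1)N1C(=O)OC[C@H]1Cc1ccccc1 | intermediate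
21 | Z-di-n-butylboron enolate of 20 (not isolated) | CCCCB(CCCC)O/C(=C\c1cc(OCc2ccccc2)c(OCc2ccccc2)cc1-c1c(OCOC)c(CC=C)c(OCc2ccccc2)cc1OCc1ccccc1)N1C(=O)OC[C@H]1Cc1ccccc1 | intermediate
22 | O-dibutylboryl aldolate of 23 (not isolated) | O=C(N1C(=O)OC[C@H]1Cc1ccccc1)[C@H](c1cc(OCc2ccccc2)c(OCc2ccccc2)cc1-c1c(OCOC)c(CC=C)c(OCc2ccccc2)cc1OCc1ccccc1)[C@@H](OB(CCCC)CCCC)Cc1c(OCOC)cc(OCc2ccccc2)cc1OCc1ccccc1 | intermediate
23 | upper aldol adduct, (2R,3S)-3-hydroxybutanoyl imide carrying the biaryl at C2 and ring A at C4 | O=C(N1C(=O)OC[C@H]1Cc1ccccc1)[C@H](c1cc(OCc2ccccc2)c(OCc2ccccc2)cc1-c1c(OCOC)c(CC=C)c(OCc2ccccc2)cc1OCc1ccccc1)[C@@H](O)Cc1c(OCOC)cc(OCc2ccccc2)cc1OCc1ccccc1 | intermediate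
24 | 3-O-TBS ether of 23 | O=C(N1C(=O)OC[C@H]1Cc1ccccc1)[C@H](c1cc(OCc2ccccc2)c(OCc2ccccc2)cc1-c1c(OCOC)c(CC=C)c(OCc2ccccc2)cc1OCc1ccccc1)[C@@H](O[Si](C)(C)C(C)(C)C)Cc1c(OCOC)cc(OCc2ccccc2)cc1OCc1ccccc1 | intermediate
25 | diol from 24, ring D 2,3-dihydroxypropyl group, both carbinol epimers (not isolated) | O=C(N1C(=O)OC[C@H]1Cc1ccccc1)[C@H](c1cc(OCc2ccccc2)c(OCc2ccccc2)cc1-c1c(OCOC)c(CC(O)CO)c(OCc2ccccc2)cc1OCc1ccccc1)[C@@H](O[Si](C)(C)C(C)(C)C)Cc1c(OCOC)cc(OCc2ccccc2)cc1OCc1ccccc1 | intermediate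
26 | biaryl aldehyde, ring D 2-oxoethyl group | O=C(N1C(=O)OC[C@H]1Cc1ccccc1)[C@H](c1cc(OCc2ccccc2)c(OCc2ccccc2)cc1-c1c(OCOC)c(CC=O)c(OCc2ccccc2)cc1OCc1ccccc1)[C@@H](O[Si](C)(C)C(C)(C)C)Cc1c(OCOC)cc(OCc2ccccc2)cc1OCc1ccccc1 | intermediate
27 | Z-di-n-butylboron enolate of 6 (not isolated) | CCCCB(CCCC)O/C(=C\c1ccc(OCc2ccccc2)c(OCc2ccccc2)c1)N1C(=O)OC[C@H]1Cc1ccccc1 | intermediate
28 | O-dibutylboryl aldolate of 29 (not isolated) | O=C(N1C(=O)OC[C@H]1Cc1ccccc1)[C@H](c1cc(OCc2ccccc2)c(OCc2ccccc2)cc1-c1c(OCOC)c(C[C@H](OB(CCCC)CCCC)[C@H](C(=O)N2C(=O)OC[C@H]2Cc2ccccc2)c2ccc(OCc3ccccc3)c(OCc3ccccc3)c2)c(OCc2ccccc2)cc1OCc1ccccc1)[C@@H](O[Si](C)(C)C(C)(C)C)Cc1c(OCOC)cc(OCc2ccccc2)cc1OCc1ccccc1 | intermediate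
29 | bis-imide mono-alcohol (lower chain 2R,3S with free C3–OH) | O=C(N1C(=O)OC[C@H]1Cc1ccccc1)[C@H](c1cc(OCc2ccccc2)c(OCc2ccccc2)cc1-c1c(OCOC)c(C[C@H](O)[C@H](C(=O)N2C(=O)OC[C@H]2Cc2ccccc2)c2ccc(OCc3ccccc3)c(OCc3ccccc3)c2)c(OCc2ccccc2)cc1OCc1ccccc1)[C@@H](O[Si](C)(C)C(C)(C)C)Cc1c(OCOC)cc(OCc2ccccc2)cc1OCc1ccccc1 | intermediate
30 | bis-imide bis-TBS ether | O=C(N1C(=O)OC[C@H]1Cc1ccccc1)[C@H](c1cc(OCc2ccccc2)c(OCc2ccccc2)cc1-c1c(OCOC)c(C[C@H](O[Si](C)(C)C(C)(C)C)[C@H](C(=O)N2C(=O)OC[C@H]2Cc2ccccc2)c2ccc(OCc3ccccc3)c(OCc3ccccc3)c2)c(OCc2ccccc2)cc1OCc1ccccc1)[C@@H](O[Si](C)(C)C(C)(C)C)Cc1c(OCOC)cc(OCc2ccccc2)cc1OCc1ccccc1 | intermediate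
31 | bis(peroxy acid) from 30 (not isolated) | OOC(=O)[C@H](c1cc(OCc2ccccc2)c(OCc2ccccc2)cc1-c1c(OCOC)c(C[C@H](O[Si](C)(C)C(C)(C)C)[C@H](C(=O)OO)c2ccc(OCc3ccccc3)c(OCc3ccccc3)c2)c(OCc2ccccc2)cc1OCc1ccccc1)[C@@H](O[Si](C)(C)C(C)(C)C)Cc1c(OCOC)cc(OCc2ccccc2)cc1OCc1ccccc1 | intermediate
32 | bis(carboxylic acid) bis-MOM ether | OC(=O)[C@H](c1cc(OCc2ccccc2)c(OCc2ccccc2)cc1-c1c(OCOC)c(C[C@H](O[Si](C)(C)C(C)(C)C)[C@H](C(O)=O)c2ccc(OCc3ccccc3)c(OCc3ccccc3)c2)c(OCc2ccccc2)cc1OCc1ccccc1)[C@@H](O[Si](C)(C)C(C)(C)C)Cc1c(OCOC)cc(OCc2ccccc2)cc1OCc1ccccc1 | intermediate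
33 | seco acid: bis(2-aryl-3-silyloxy carboxylic acid) with free ring A and ring D phenols | OC(=O)[C@H](c1cc(OCc2ccccc2)c(OCc2ccccc2)cc1-c1c(O)c(C[C@H](O[Si](C)(C)C(C)(C)C)[C@H](C(O)=O)c2ccc(OCc3ccccc3)c(OCc3ccccc3)c2)c(OCc2ccccc2)cc1OCc1ccccc1)[C@@H](O[Si](C)(C)C(C)(C)C)Cc1c(O)cc(OCc2ccccc2)cc1OCc1ccccc1 | intermediate
34 | ring F-closed monoacid (lower flavan formed, upper seco acid; not isolated) | OC(=O)[C@H](c1cc(OCc2ccccc2)c(OCc2ccccc2)cc1-c1c(OCc2ccccc2)cc(OCc2ccccc2)c2c1O[C@H](c1ccc(OCc3ccccc3)c(OCc3ccccc3)c1)[C@@H](O[Si](C)(C)C(C)(C)C)C2)[C@@H](O[Si](C)(C)C(C)(C)C)Cc1c(O)cc(OCc2ccccc2)cc1OCc1ccccc1 | intermediate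
35 | octa-O-benzyl-3,3″-bis-O-TBS-catechin-(6′→8)-catechin | c1ccccc1COc1cc(OCc2ccccc2)c2c(c1)O[C@H](c1cc(OCc3ccccc3)c(OCc3ccccc3)cc1-c1c(OCc3ccccc3)cc(OCc3ccccc3)c3c1O[C@H](c1ccc(OCc4ccccc4)c(OCc4ccccc4)c1)[C@@H](O[Si](C)(C)C(C)(C)C)C3)[C@@H](O[Si](C)(C)C(C)(C)C)C2 | intermediate
36 | octa-O-benzyl-catechin-(6′→8)-catechin | c1ccccc1COc1cc(OCc2ccccc2)c2c(c1)O[C@H](c1cc(OCc3ccccc3)c(OCc3ccccc3)cc1-c1c(OCc3ccccc3)cc(OCc3ccccc3)c3c1O[C@H](c1ccc(OCc4ccccc4)c(OCc4ccccc4)c1)[C@@H](O)C3)[C@@H](O)C2 | intermediate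
37 | catechin-(6′→8)-catechin (CNP0353739.1) | Oc1cc(O)c2c(c1)O[C@H](c1cc(O)c(O)cc1-c1c(O)cc(O)c3c1O[C@H](c1ccc(O)c(O)c1)[C@@H](O)C3)[C@@H](O)C2 | target

**Step count and risks**

Total: 24 steps. Longest linear sequence: 17 steps (9 → 10 → 11 → 15 → 16 → 17 → 18 → 20 → 23 → 24 → 26 → 29 → 30 → 32 → 33 → 35 → 36 → 37).

Steps most likely to fail:

1. Step 22 (anodic double ring closure). The anode may oxidise the free phenol rings A and D, or the electron-rich chromans just formed, instead of the carboxylates. The electrode may foul, a hydride may shift from C3 to the cation, the second decarboxylation may stall, or the closure may be poorly trans-selective. Fallback: setting out from seco acid 33, both carboxyl groups would be esterified with N-hydroxyphthalimide (DIC, CH2Cl2, 0 °C) to give the bis(N-acyloxyphthalimide) F1. Irradiation with blue light in the presence of an organic phenothiazine photocatalyst and LiBF4 in MeCN/CH2Cl2 would reduce each ester, expel CO2 and phthalimide, and let the catalyst radical cation oxidise the benzylic radical to the same C2 cation. This radical–polar crossover decarboxylative C–O bond formation is a known reaction of such redox-active esters with oxygen nucleophiles. The ortho phenols would capture the cations as before, rejoining the route at 35. The oxidant in this variant is much too weak to attack phenols.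

2. Step 12 (Suzuki coupling). Oxidative addition into the di-ortho-oxygenated, electron-rich bromide may be slow, the boronate may protodeboronate, and palladium hydride may move the allyl double bond into conjugation. Fallback: the roles of the rings are exchanged and no boron or aqueous base is used. Setting out from bromide 16, bromine–lithium exchange (n-BuLi, THF, −78 °C) would give the aryllithium F2, and ZnCl2 would convert it into the arylzinc chloride F3. Negishi coupling of F3 with the unhindered bromo ester 7 (Pd2(dba)3, SPhos, THF, 60 °C) would return to biaryl ester 17.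

3. Step 15 (first aldol). Enolisation and addition may be slow because the enolate carbon is flanked by the ortho ring D aryl group, facial selectivity may erode, and the enolisable aldehyde may self-condense. Fallback: the C2–C3 bond is made before the biaryl bond.
   - Setting out from bromo ester 7, saponification (LiOH) would give the bromo acid F4.
   - Its mixed pivalic anhydride F5 would acylate 4 to give the bromo imide F6.
   - The Z-boron enolate F7 (Bu2BOTf, iPr2NEt) would add to aldehyde 14 to give the boron aldolate F8 and, after oxidative work-up, the aldol adduct F9, which has an ortho bromine in place of the bulky ortho aryl group.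
   - Silylation (TBSOTf, 2,6-lutidine) would give the TBS ether F10.
   - Base-free Negishi coupling of F10 with the arylzinc chloride F3 (made from 16 as above) would then form the biaryl bond and rejoin the route at 24.

**Further compounds**

F1 | step 22 | bis(N-acyloxyphthalimide) of seco acid 33 | O=C(ON1C(=O)c2ccccc2C1=O)[C@H](c1cc(OCc2ccccc2)c(OCc2ccccc2)cc1-c1c(O)c(C[C@H](O[Si](C)(C)C(C)(C)C)[C@H](C(=O)ON2C(=O)c3ccccc3C2=O)c2ccc(OCc3ccccc3)c(OCc3ccccc3)c2)c(OCc2ccccc2)cc1OCc1ccccc1)[C@@H](O[Si](C)(C)C(C)(C)C)Cc1c(O)cc(OCc2ccccc2)cc1OCc1ccccc1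
F2 | step 12 | [3-allyl-4,6-bis(benzyloxy)-2-(methoxymethoxy)phenyl]lithium | C=CCc1c(OCOC)c([Li])c(OCc2ccccc2)cc1OCc1ccccc1
F3 | step 12 | [3-allyl-4,6-bis(benzyloxy)-2-(methoxymethoxy)phenyl]zinc chloride | C=CCc1c(OCOC)c([Zn]Cl)c(OCc2ccccc2)cc1OCc1ccccc1
F4 | step 15 | [4,5-bis(benzyloxy)-2-bromophenyl]acetic acid | OC(=O)Cc1cc(OCc2ccccc2)c(OCc2ccccc2)cc1Br
F5 | step 15 | mixed pivalic anhydride of F4 | CC(C)(C)C(=O)OC(=O)Cc1cc(OCc2ccccc2)c(OCc2ccccc2)cc1Br
F6 | step 15 | (R)-4-benzyl-3-{[4,5-bis(benzyloxy)-2-bromophenyl]acetyl}oxazolidin-2-one | O=C(Cc1cc(OCc2ccccc2)c(OCc2ccccc2)cc1Br)N1C(=O)OC[C@H]1Cc1ccccc1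
F7 | step 15 | Z-di-n-butylboron enolate of F6 | CCCCB(CCCC)O/C(=C\c1cc(OCc2ccccc2)c(OCc2ccccc2)cc1Br)N1C(=O)OC[C@H]1Cc1ccccc1
F8 | step 15 | O-dibutylboryl aldolate of F9 | O=C(N1C(=O)OC[C@H]1Cc1ccccc1)[C@H](c1cc(OCc2ccccc2)c(OCc2ccccc2)cc1Br)[C@@H](OB(CCCC)CCCC)Cc1c(OCOC)cc(OCc2ccccc2)cc1OCc1ccccc1
F9 | step 15 | (R)-4-benzyl-3-[(2R,3S)-2-[4,5-bis(benzyloxy)-2-bromophenyl]-4-[2,4-bis(benzyloxy)-6-(methoxymethoxy)phenyl]-3-hydroxybutanoyl]oxazolidin-2-one | O=C(N1C(=O)OC[C@H]1Cc1ccccc1)[C@H](c1cc(OCc2ccccc2)c(OCc2ccccc2)cc1Br)[C@@H](O)Cc1c(OCOC)cc(OCc2ccccc2)cc1OCc1ccccc1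
F10 | step 15 | 3-O-TBS ether of F9 | O=C(N1C(=O)OC[C@H]1Cc1ccccc1)[C@H](c1cc(OCc2ccccc2)c(OCc2ccccc2)cc1Br)[C@@H](O[Si](C)(C)C(C)(C)C)Cc1c(OCOC)cc(OCc2ccccc2)cc1OCc1ccccc1
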